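**Retrosynthetic overview**
- The target is disconnected by a 1,2-methyl shift (C-10 to C-9) back to a cis-fused labda-8,13-diene; protonation at C-8 starts the shift and loss of H-1 ends it.
- The labdadiene comes from a B-alkyl Suzuki coupling (C-9–C-11 bond) of a C6 dienol-derived borane with the enol triflate of a cis-decalone.
- Ring A of the decalone is closed by intramolecular enolate alkylation (C-1–C-10); the C-4 quaternary carbon comes from an ester-enolate alkylation.
- C-5 is set by a catalytic asymmetric Mukaiyama–Michael addition of a propanoate ketene silyl acetal to 2-methylcyclohex-2-en-1-one.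
- Ring order: ring B is purchased, ring A is annulated in step 4, and the last step rearranges the skeleton without forming a ring.

Assumption: the SMILES is taken as drawn, (4S,5R,8R,9S), with H-5 on the same face as the C-8 and C-9 methyl groups; locants C-1 to C-15 follow labdane/halimane numbering.

**Step 1**
Reactants: 1 methyl propanoate
Product: 3 (E)-1-methoxy-1-(trimethylsilyloxy)prop-1-ene, via lithium propanoate enolate 2 (not isolated)
Conditions: LDA, THF, −78 °C; then Me3SiCl, −78 °C to rt
Reagents that add atoms: chlorotrimethylsilane (C[Si](C)(C)Cl)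
Why: Kinetic deprotonation of the ester and O-silylation of the lithium enolate is the standard Ireland-type preparation of a ketene silyl acetal, and no stereocentre is formed.

**Step 2**
Reactants: 3 (E)-1-methoxy-1-(trimethylsilyloxy)prop-1-ene; 4 2-methylcyclohex-2-en-1-one
Product: 5 methyl 2-[(1S)-2-methyl-3-(trimethylsilyloxy)cyclohex-2-en-1-yl]propanoate (both epimers at C-2 of the propanoate)
Conditions: oxazaborolidinium triflimide from (S)-α,α-diphenylprolinol, o-tolylboronic acid and HNTf2 (20 mol %), Ph3PO (25 mol %), toluene, −20 °C, non-aqueous work-up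
Reagents that add atoms: none
Why: This is an oxazaborolidinium-catalysed asymmetric Mukaiyama–Michael addition to a cyclic enone, in which the ketene acetal attacks the Re face of C-3 of the catalyst-bound enone to set the ring stereocentre as (1S) (the (R)-catalyst is used if the sense proves opposite), the silyl group ends on the enolate oxygen, and the epimeric centre next to the ester is erased in step 3.

**Step 3**
Reactants: 5 methyl 2-[(1S)-2-methyl-3-(trimethylsilyloxy)cyclohex-2-en-1-yl]propanoate; 6 1,3-dibromopropane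
Product: 8 methyl (2S)-5-bromo-2-methyl-2-[(1R)-2-methyl-3-(trimethylsilyloxy)cyclohex-2-en-1-yl]pentanoate, via lithium ester enolate 7 (not isolated)
Conditions: LDA, THF/DMPU, −78 °C; then 6 (3 equiv), −78 to −20 °C
Reagents that add atoms: none
Why: This ester-enolate alkylation creates the C-4 quaternary carbon, because with the ring hydrogen eclipsing the enolate plane (allylic 1,3-strain) the electrophile enters anti to the ring carbon that carries the vinylic methyl and silyloxy groups, which gives (2S), and excess dibromide prevents double alkylation.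

**Step 4**
Reactants: 8 methyl (2S)-5-bromo-2-methyl-2-[(1R)-2-methyl-3-(trimethylsilyloxy)cyclohex-2-en-1-yl]pentanoate
Product: 10 methyl (1S,4aR,8aR)-1,4a-dimethyl-5-oxodecahydronaphthalene-1-carboxylate, via ammonium ketone enolate 9 (not isolated)
Conditions: Bu4N[Ph3SiF2] (TBAT, 1.2 equiv), THF, 0 to 40 °C
Reagents that add atoms: none
Why: Fluoride unmasks the regiodefined tetrasubstituted enolate, which closes ring A by 6-exo-tet C-alkylation (Michael-initiated ring-closure logic), and because allylic 1,2-strain with the enolate methyl keeps the side chain pseudoaxial the bromide is reached on the same face, so the angular methyl ends cis to the ring-fusion hydrogen.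

**Step 5**
Reactants: 10 methyl (1S,4aR,8aR)-1,4a-dimethyl-5-oxodecahydronaphthalene-1-carboxylate
Product: 12 methyl (1S,4aR,8aR)-1,4a,6-trimethyl-5-oxodecahydronaphthalene-1-carboxylate (both C-6 epimers), via lithium ketone enolate 11 (not isolated)
Conditions: LDA (1.1 equiv), THF, −78 °C; then MeI, −78 to 0 °C
Reagents that add atoms: iodomethane (CI)
Why: Kinetic enolate methylation can occur only at this position (the other alpha carbon and the ester alpha carbon are quaternary), and the epimer mixture is harmless because this carbon becomes sp2 in step 6 and is set in step 10.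

**Step 6**
Reactants: 12 methyl (1S,4aR,8aR)-1,4a,6-trimethyl-5-oxodecahydronaphthalene-1-carboxylate
Product: 14 methyl (1S,4aR,8aR)-1,4a,6-trimethyl-5-(trifluoromethanesulfonyloxy)-1,2,3,4,4a,7,8,8a-octahydronaphthalene-1-carboxylate, via potassium enolate 13 (not isolated)
Conditions: KHMDS, THF, −78 to 0 °C; then PhNTf2, −78 °C to rt
Reagents that add atoms: N-phenylbis(trifluoromethanesulfonimide) (O=S(=O)(N(c1ccccc1)S(=O)(=O)C(F)(F)F)C(F)(F)F)
Why: Deprotonation of the single alpha hydrogen and O-triflation (enol triflate formation, as for 2,2,6-trimethylcyclohexanone) gives the tetrasubstituted triflate without touching the quaternary ester.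

**Step 7**
Reactants: 15 (2E)-3-methylpent-2-en-4-yn-1-ol
Product: 16 (2E)-3-methylpenta-2,4-dien-1-ol
Conditions: H2 (1 atm), Pd/CaCO3 poisoned with Pb(OAc)2 (Lindlar catalyst), quinoline, EtOAc, rt
Reagents that add atoms: none
Why: Lindlar semihydrogenation stops at the terminal vinyl group and leaves the (E)-trisubstituted alkene, so the side-chain geometry is carried over from the starting material.

**Step 8**
Reactants: 16 (2E)-3-methylpenta-2,4-dien-1-ol; 14 methyl (1S,4aR,8aR)-1,4a,6-trimethyl-5-(trifluoromethanesulfonyloxy)-1,2,3,4,4a,7,8,8a-octahydronaphthalene-1-carboxylate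
Product: 18 methyl (1S,4aR,8aR)-5-[(3E)-5-hydroxy-3-methylpent-3-en-1-yl]-1,4a,6-trimethyl-1,2,3,4,4a,7,8,8a-octahydronaphthalene-1-carboxylate, via bis-boron hydroboration adduct 17 (not isolated)
Conditions: 9-BBN (2.2 equiv), THF, 0 °C to rt; then 14, PdCl2(dppf) (10 mol %), AsPh3, Cs2CO3, DMF/H2O, 50 °C
Reagents that add atoms: none
Why: 9-BBN adds anti-Markovnikov only to the monosubstituted alkene of the diene (the hydroxyl is carried as its borinate), and the B-alkyl Suzuki–Miyaura coupling with the hindered enol triflate forms the C-9–C-11 bond with the E alkene intact and no new stereocentre.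

**Step 9**
Reactants: 18 methyl (1S,4aR,8aR)-5-[(3E)-5-hydroxy-3-methylpent-3-en-1-yl]-1,4a,6-trimethyl-1,2,3,4,4a,7,8,8a-octahydronaphthalene-1-carboxylate
Product: 19 methyl (1S,4aR,8aR)-5-[(3E)-5-acetoxy-3-methylpent-3-en-1-yl]-1,4a,6-trimethyl-1,2,3,4,4a,7,8,8a-octahydronaphthalene-1-carboxylate
Conditions: Ac2O, pyridine, DMAP (cat.), CH2Cl2, 0 °C to rt
Reagents that add atoms: acetic anhydride (CC(=O)OC(C)=O)
Why: This is a standard DMAP-catalysed acetylation of the primary allylic alcohol, placed before the acid step because the acetate is a far poorer leaving group and pi-nucleophile than the free alcohol.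

**Step 10**
Reactants: 19 methyl (1S,4aR,8aR)-5-[(3E)-5-acetoxy-3-methylpent-3-en-1-yl]-1,4a,6-trimethyl-1,2,3,4,4a,7,8,8a-octahydronaphthalene-1-carboxylate
Product: 20 methyl (1S,5S,6R,8aR)-5-[(3E)-5-acetoxy-3-methylpent-3-en-1-yl]-1,5,6-trimethyl-1,2,3,5,6,7,8,8a-octahydronaphthalene-1-carboxylate
Conditions: confined imidodiphosphorimidate Brønsted acid (IDPi from two 3,3'-bis[3,5-bis(trifluoromethyl)phenyl]-BINOL units, N-triflyl core; 5 mol %, matched enantiomer giving 20), CHCl3, −20 °C to rt, stopped at full conversion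
Reagents that add atoms: none
Why: Proposed new method: the confined acid protonates the tetrasubstituted alkene at C-8 on the face anti to the pseudoaxial angular methyl (the bulky acid avoids the syn-axial methyl and the C–CH3 bond is antiperiplanar), the methyl migrates suprafacially from C-10 to C-9 inside the contact ion pair (which puts the C-9 methyl on the H-5 face, the side chain opposite, and the C-8 methyl cis to the migrated methyl), and the counteranion held on the protonation face removes H-1 rather than H-5 (which lies on the other face) to give the 1(10)-alkene, while the ester at C-4 disfavours a further hydride shift from C-5 and the allylic acetate stays a spectator as it does in acid-mediated cyclisations of farnesyl acetate; the closest known reaction types are IDPi-catalysed Wagner–Meerwein shifts of alkenyl cycloalkanes and stoichiometric acid-mediated backbone (friedo) rearrangements of labdane- and drimane-type olefins and epoxides.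

**Compound list**
1 | methyl propanoate | CCC(=O)OC | starting material
2 | lithium enolate of methyl propanoate (O–Li trans to the C-methyl) | C/C=C(OC)/O[Li] | intermediate
3 | (E)-1-methoxy-1-(trimethylsilyloxy)prop-1-ene | C/C=C(OC)/O[Si](C)(C)C | intermediate
4 | 2-methylcyclohex-2-en-1-one | CC1=CCCCC1=O | starting material
5 | methyl 2-[(1S)-2-methyl-3-(trimethylsilyloxy)cyclohex-2-en-1-yl]propanoate | COC(=O)C(C)[C@@H]1CCCC(O[Si](C)(C)C)=C1C | intermediate
6 | 1,3-dibromopropane | BrCCCBr | starting material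
7 | lithium ester enolate of 5 | COC(O[Li])=C(C)[C@@H]1CCCC(O[Si](C)(C)C)=C1C | intermediate
8 | methyl (2S)-5-bromo-2-methyl-2-[(1R)-2-methyl-3-(trimethylsilyloxy)cyclohex-2-en-1-yl]pentanoate | COC(=O)[C@@](C)(CCCBr)[C@@H]1CCCC(O[Si](C)(C)C)=C1C | intermediate
9 | tetrabutylammonium (3R)-3-[(2S)-5-bromo-1-methoxy-2-methyl-1-oxopentan-2-yl]-2-methylcyclohex-1-en-1-olate | COC(=O)[C@@](C)(CCCBr)[C@@H]1CCCC([O-])=C1C.CCCC[N+](CCCC)(CCCC)CCCC | intermediate
10 | methyl (1S,4aR,8aR)-1,4a-dimethyl-5-oxodecahydronaphthalene-1-carboxylate (cis-fused) | COC(=O)[C@@]1(C)CCC[C@]2(C)[C@H]1CCCC2=O | intermediate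
11 | lithium enolate of 10 (enolate toward C-6) | COC(=O)[C@@]1(C)CCC[C@]2(C)[C@H]1CCC=C2O[Li] | intermediate
12 | methyl (1S,4aR,8aR)-1,4a,6-trimethyl-5-oxodecahydronaphthalene-1-carboxylate (C-6 epimers) | COC(=O)[C@@]1(C)CCC[C@]2(C)[C@H]1CCC(C)C2=O | intermediate
13 | potassium enolate of 12 | COC(=O)[C@@]1(C)CCC[C@]2(C)[C@H]1CCC(C)=C2O[K] | intermediate
14 | methyl (1S,4aR,8aR)-1,4a,6-trimethyl-5-(trifluoromethanesulfonyloxy)-1,2,3,4,4a,7,8,8a-octahydronaphthalene-1-carboxylate | COC(=O)[C@@]1(C)CCC[C@]2(C)[C@H]1CCC(C)=C2OS(=O)(=O)C(F)(F)F | intermediate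
15 | (2E)-3-methylpent-2-en-4-yn-1-ol | C#C/C(C)=C/CO | starting material
16 | (2E)-3-methylpenta-2,4-dien-1-ol | C=C/C(C)=C/CO | intermediate
17 | 9-[(3E)-5-(9-borabicyclo[3.3.1]nonan-9-yloxy)-3-methylpent-3-en-1-yl]-9-borabicyclo[3.3.1]nonane | B1(CC/C(C)=C/COB2C3CCCC2CCC3)C2CCCC1CCC2 | intermediate
18 | methyl (1S,4aR,8aR)-5-[(3E)-5-hydroxy-3-methylpent-3-en-1-yl]-1,4a,6-trimethyl-1,2,3,4,4a,7,8,8a-octahydronaphthalene-1-carboxylate | COC(=O)[C@@]1(C)CCC[C@]2(C)[C@H]1CCC(C)=C2CC/C(C)=C/CO | intermediate
19 | methyl (1S,4aR,8aR)-5-[(3E)-5-acetoxy-3-methylpent-3-en-1-yl]-1,4a,6-trimethyl-1,2,3,4,4a,7,8,8a-octahydronaphthalene-1-carboxylate | COC(=O)[C@@]1(C)CCC[C@]2(C)[C@H]1CCC(C)=C2CC/C(C)=C/COC(C)=O | intermediate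
20 | methyl (1S,5S,6R,8aR)-5-[(3E)-5-acetoxy-3-methylpent-3-en-1-yl]-1,5,6-trimethyl-1,2,3,5,6,7,8,8a-octahydronaphthalene-1-carboxylate | COC(=O)[C@@]1(C)CCC=C2[C@H]1CC[C@@H](C)[C@]2(C)CC/C(C)=C/COC(C)=O | target

**Step count**
Total steps: 10. Longest linear sequence: 9 (steps 1–6, 8, 9, 10; step 7 is the only side branch).

**Steps most likely to fail**

Step 10 (the proposed new step). The risks are proton loss at C-5 to the 5(10)-alkene, protonation on the other face giving the C-8 epimer, and capture of the C-10 cation by the side-chain alkene. The fallback uses known chemistry only and no cationic shift: the C-9 quaternary centre is made by conjugate addition and enolate alkylation, and ring A is closed last by a Diels–Alder reaction. It sets out from 4 and 16 and comes back at 20.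
- Dienol 16 is silylated (TBSCl, imidazole) to tert-butyl(dimethyl){[(2E)-3-methylpenta-2,4-dien-1-yl]oxy}silane F1.
- 9-BBN hydroboration followed by iodinolysis (I2, NaOMe) gives tert-butyl{[(2E)-5-iodo-3-methylpent-2-en-1-yl]oxy}dimethylsilane F2.
- Enone 4 undergoes copper-catalysed asymmetric conjugate addition of Me3Al (Cu(OTf)2, chiral phosphoramidite, Et2O, −30 °C) with TMSOTf trapping to give {[(3R)-2,3-dimethylcyclohex-1-en-1-yl]oxy}trimethylsilane F3.
- MeLi, then F2 in THF/HMPA, alkylates anti to the 3-methyl group and gives (2S,3R)-2-[(3E)-5-{[tert-butyl(dimethyl)silyl]oxy}-3-methylpent-3-en-1-yl]-2,3-dimethylcyclohexan-1-one F4.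
- KHMDS/PhNTf2 gives (5R,6S)-6-[(3E)-5-{[tert-butyl(dimethyl)silyl]oxy}-3-methylpent-3-en-1-yl]-5,6-dimethylcyclohex-1-en-1-yl trifluoromethanesulfonate F5.
- Stille coupling with tributyl(vinyl)stannane (Pd(PPh3)4, LiCl, THF, reflux) gives tert-butyl({(2E)-5-[(1S,6R)-2-ethenyl-1,6-dimethylcyclohex-2-en-1-yl]-3-methylpent-2-en-1-yl}oxy)dimethylsilane F6.
- Thermal Diels–Alder reaction with methyl methacrylate (neat, BHT, 130 °C) proceeds ortho and endo, anti to the pseudoaxial C-9 methyl, and gives methyl (1S,5S,6R,8aR)-5-[(3E)-5-{[tert-butyl(dimethyl)silyl]oxy}-3-methylpent-3-en-1-yl]-1,5,6-trimethyl-1,2,3,5,6,7,8,8a-octahydronaphthalene-1-carboxylate F7.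
- TBAF gives methyl (1S,5S,6R,8aR)-5-[(3E)-5-hydroxy-3-methylpent-3-en-1-yl]-1,5,6-trimethyl-1,2,3,5,6,7,8,8a-octahydronaphthalene-1-carboxylate F8, and Ac2O/pyridine gives 20.

Step 3. The risk is low or reversed diastereoselectivity at the new quaternary carbon, which rests on acyclic 1,2-induction. The fallback reverses the order in which the two C-4 substituents are introduced, which is stereo-complementary: the same enolate face then delivers the methyl group in place of the three-carbon chain. It sets out from 4 (with purchased 5-bromopentanoyl chloride) and comes back at 8.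
- 5-Bromopentanoyl chloride with MeOH/pyridine gives methyl 5-bromopentanoate F9.
- LDA/Me3SiCl at −78 °C gives [(5-bromo-1-methoxypent-1-en-1-yl)oxy]trimethylsilane F10.
- The catalysed Mukaiyama–Michael addition of step 2 to 4 gives methyl 5-bromo-2-[(1S)-2-methyl-3-(trimethylsilyloxy)cyclohex-2-en-1-yl]pentanoate F11.
- LDA then MeI gives 8 when the electrophile prefers the face syn to the methyl-bearing ring carbon, which is the case in which step 3 itself gives the wrong epimer.

Step 2. The risk is low rate or enantioselectivity, because the alpha-methyl enone is an extension of the cyclic enones for which this catalysed addition is established. The fallback uses the parent enone and introduces the ring methyl afterwards. It sets out from 3 (with purchased cyclohex-2-en-1-one) and comes back at 5.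
- The oxazaborolidinium triflimide catalyst (from whichever enantiomeric series delivers the (1R) adduct) with cyclohex-2-en-1-one gives methyl 2-[(1R)-3-(trimethylsilyloxy)cyclohex-2-en-1-yl]propanoate F12.
- Regiospecific fluoride-mediated C-methylation (TBAT, MeI, THF) gives methyl 2-[(1R,2S)-2-methyl-3-oxocyclohexyl]propanoate F13.
- Thermodynamic silylation (Me3SiCl, NaI, Et3N, MeCN) gives the tetrasubstituted silyl enol ether 5.

**Further compounds**
F1 | step 10 | tert-butyl(dimethyl){[(2E)-3-methylpenta-2,4-dien-1-yl]oxy}silane | C=C/C(C)=C/CO[Si](C)(C)C(C)(C)C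
F2 | step 10 | tert-butyl{[(2E)-5-iodo-3-methylpent-2-en-1-yl]oxy}dimethylsilane | ICC/C(C)=C/CO[Si](C)(C)C(C)(C)C
F3 | step 10 | {[(3R)-2,3-dimethylcyclohex-1-en-1-yl]oxy}trimethylsilane | C[C@@H]1CCCC(O[Si](C)(C)C)=C1C
F4 | step 10 | (2S,3R)-2-[(3E)-5-{[tert-butyl(dimethyl)silyl]oxy}-3-methylpent-3-en-1-yl]-2,3-dimethylcyclohexan-1-one | C[C@@H]1CCCC(=O)[C@@]1(C)CC/C(C)=C/CO[Si](C)(C)C(C)(C)C
F5 | step 10 | (5R,6S)-6-[(3E)-5-{[tert-butyl(dimethyl)silyl]oxy}-3-methylpent-3-en-1-yl]-5,6-dimethylcyclohex-1-en-1-yl trifluoromethanesulfonate | C[C@@H]1CCC=C(OS(=O)(=O)C(F)(F)F)[C@@]1(C)CC/C(C)=C/CO[Si](C)(C)C(C)(C)C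
F6 | step 10 | tert-butyl({(2E)-5-[(1S,6R)-2-ethenyl-1,6-dimethylcyclohex-2-en-1-yl]-3-methylpent-2-en-1-yl}oxy)dimethylsilane | C[C@@H]1CCC=C(C=C)[C@@]1(C)CC/C(C)=C/CO[Si](C)(C)C(C)(C)C
F7 | step 10 | methyl (1S,5S,6R,8aR)-5-[(3E)-5-{[tert-butyl(dimethyl)silyl]oxy}-3-methylpent-3-en-1-yl]-1,5,6-trimethyl-1,2,3,5,6,7,8,8a-octahydronaphthalene-1-carboxylate | COC(=O)[C@@]1(C)CCC=C2[C@H]1CC[C@@H](C)[C@]2(C)CC/C(C)=C/CO[Si](C)(C)C(C)(C)C
F8 | step 10 | methyl (1S,5S,6R,8aR)-5-[(3E)-5-hydroxy-3-methylpent-3-en-1-yl]-1,5,6-trimethyl-1,2,3,5,6,7,8,8a-octahydronaphthalene-1-carboxylate | COC(=O)[C@@]1(C)CCC=C2[C@H]1CC[C@@H](C)[C@]2(C)CC/C(C)=C/CO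
F9 | step 3 | methyl 5-bromopentanoate | COC(=O)CCCCBr
F10 | step 3 | [(5-bromo-1-methoxypent-1-en-1-yl)oxy]trimethylsilane | BrCCC/C=C(OC)/O[Si](C)(C)C
F11 | step 3 | methyl 5-bromo-2-[(1S)-2-methyl-3-(trimethylsilyloxy)cyclohex-2-en-1-yl]pentanoate | COC(=O)C(CCCBr)[C@@H]1CCCC(O[Si](C)(C)C)=C1C
F12 | step 2 | methyl 2-[(1R)-3-(trimethylsilyloxy)cyclohex-2-en-1-yl]propanoate | COC(=O)C(C)[C@@H]1CCCC(O[Si](C)(C)C)=C1
F13 | step 2 | methyl 2-[(1R,2S)-2-methyl-3-oxocyclohexyl]propanoate | COC(=O)C(C)[C@@H]1CCCC(=O)[C@H]1C
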